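## The problem

Chermebilaene B (40) is a hexacyclic C25 meroterpenoid built on one cyclohexane (ring A, C5–C10) that carries two adjacent spiro centres. C10 is shared with a δ-lactone (ring B: C10, C1, C2, C3(=O), O, C19) and C9 with a tetrahydrofuran (ring C: C9, C11, C12, C13, O). Ring C is fused through C12–C13 to a cage of a tetrahydropyran (C12, C14, C15, C18, O, C13), a γ-lactone (C15, C16(=O), O, C17, C18) and a 1,3-dioxolane (C13, O, C17, C18, O), so C13 is an orthoester carbon, C17 a ketal carbon, and C4 on C5 is the carbinol carbon. Eleven stereocentres must be set: C5, C7, C8, C9, C10 on ring A (two quaternary) and C12, C13, C14, C15, C17, C18 in the cage. C10 can control C5, C8, C7 and C9 while ring A is part of a rigid bicycle, because reagents then arrive opposite the axial C10 substituent. C9 can control C12 through the faces of ring C, C12 must control C14 across a single bond (the weakest link), C13 and C17 follow from the cage, and C15 and C18 can be corrected only while they sit next to a carbonyl group. The C8 methyl is axial and syn to C19, so it needs kinetic hydrogen delivery; the cage is acid-labile, the two lactones have α-CH2 groups a base cannot tell apart, the tertiary alcohol dehydrates, and a C7 ketone would expel the acylated C9 oxygen by β-elimination. The enabling feature is that the ring B carbonyl C3 and the carbinol carbon C4 on the neighbouring ring A carbon C5 are the two ends of one broken bond: with C3–C4 restored, C1–C5 and C10 form a 2,2-dimethylcyclohexanone trans-fused to ring A whose angular substituent is the lactone oxymethylene C19, the arrangement in which Norrish type 1 cleavage and ketene capture turn a ketone into ring B.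

## Retrosynthesis

**C4–O and the silyl ether (40 ⇒ 39 ⇒ 38).** The last cuts remove the silyl group and replace C4–OH by C4–H. Carrying a free tertiary alcohol through hydride, enolate and acid steps would cost a protecting group and invite dehydration. Isopropyl compound 38 is what the ring-opening step delivers. The forward step needs a site-selective tertiary C–H hydroxylation; C4–H is the only tertiary C–H without an oxygen within two bonds.

**The cage (38 ⇒ 36).** Three C–O bonds are cut: C13–O18, C13–O–C17 and C16–O–C17. This leaves ring C as a γ-lactone with a side chain that holds a methyl ester, a secondary alcohol and a masked methyl ketone. No C–C bond of the cage is formed late, and C13 and C17 need no separate control. The alternative of making a carbocycle and cleaving it oxidatively (see Roads not taken) costs more redox steps. The forward reaction is an acid-mediated, thermodynamically driven closure.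

**C12–C14 (36 ⇒ 35 ⇒ 30 + 33).** The γ-lactone carbonyl and the ester are 1,5-related, so the C12–C14 bond is cut as a Michael addition, and the C18 C–H bond as a ketone reduction. Acceptor 33 comes in one step from a commercial β-keto ester. Because a base cannot distinguish the two lactones, the C12 enolate must be generated regiospecifically. An α-methylene lactone in 30 does this: conjugate hydride addition gives the enolate and the C12 methyl at once. The forward step must select the C8 face of the enolate and one face of the acceptor.

**Ring B (30 ⇒ 28), the key cut.** The lactone C3–O19 bond is cut and C3–C4 is reconnected. Ring B, the quaternary spiro centre C10 and the C5/C10 relationship then reduce to the ring fusion of a trans-decalone, which asymmetric Robinson annulation chemistry supplies. Lactonization of a seco acid would need the same ring cleavage done separately. Baeyer–Villiger oxidation with acyl transfer needs a strong peracid on a hindered ketone beside an acrylate, and is kept as the fallback. The forward reaction needs α-cleavage on the C4 side, hydrogen transfer to give a ketene, and capture by the C19 hydroxyl.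

**Ring C lactone (28 ⇒ 27 ⇒ 24 + 25).** C9–C11 and the lactone C–O bond are cut to ketone 24 and ethyl 2-(bromomethyl)acrylate (25). One step forms the quaternary C9 and the methylene lactone. A ketyl–acrylate coupling would give the saturated lactone and leave the enolate problem unsolved. The nucleophile must add axially, opposite C19 and the C8 methyl.

**C5, C7, C8 (24 ⇒ 23 ⇒ 22 ⇒ 21 ⇒ 19 ⇒ 15).** The C8–CH3 carbon is traced to a Mannich methylenation, and the hydrogens at C8, C5 and C7 are all delivered from the α face. Direct enolate methylation would give the equatorial methyl, and additions to C7 of an enone would give the axial oxygen. C9 must be an alcohol with a 9α-hydrogen at this stage: a lactone oxygen at C9 would be eliminated by the C7 enolate, and an axial C11 would block axial hydride delivery to C7.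

**Decalin functional groups (15 ⇒ 14 ⇒ 12 ⇒ 11 ⇒ 10 ⇒ 9 ⇒ 7 ⇒ 6 ⇒ 5).** The angular allyl group is trimmed by two carbons to C19. C7 is oxidised through the C5=C6 alkene that deconjugative gem-dimethylation leaves behind. The two carbonyls are told apart by reducing C9 (benzyl ether, removed for free in the hydrogenation) and ketalising C3.

**The bicycle (5 ⇒ 3 ⇒ 1 + 2).** A Robinson annulation in two steps sets C10, the only stereocentre not derived from another.

## Roads not taken

**Alternative 1:** Ring A is cut at C7–C8. Aldehyde A1, which already holds ring B, C5, C10 and a trisubstituted alkene on C10, would close by a Lewis-acid-promoted type 2 carbonyl-ene reaction to methylenecyclohexanol A2.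
- *Merits:* one step makes ring A, C7 and C8 and leaves the exocyclic alkene at C9 ready for ring C. This is shorter than the five steps (7 and 11–14) the chosen plan spends on C7 and C8.
- *Weak points:* A1 needs the quaternary C10 and C5 set in a monocyclic lactone, where nothing rigid relays stereochemistry. The sense of induction from C5/C10 to C7/C8 in the ene transition state is open. C9 would still have to be made quaternary afterwards with facial control.
- *Comparison:* the chosen plan gets C5/C10 from a ring fusion and C9 from an axial addition, at the price of more steps on ring A.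

**Alternative 2:** C11–C12 and C9–O are cut. Anodic oxidation of methyl 3,5-dimethylorsellinate A4 in the presence of alkene A3 would give spiro dienone A5 by a dearomative [3+2] reaction.
- *Merits:* it is biomimetic and the most convergent route to the southern half, bringing in all eight cage carbons in one step.
- *Weak points:* the face of C9 and the C9/C12 relationship are set in a cationic closure with no obvious bias. The hexasubstituted arene is hindered and can couple with itself. A5 is still far from the cage: a tetrasubstituted enone must be reduced with control of C14 and C15, C18 must be reduced, and the C13–C17 bond must be cleaved oxidatively.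
- *Comparison:* this road is better in convergence. The chosen plan sets against it a C9 centre made under steric control and a cage closed without late redox steps. A3 itself would still need a ring A/B synthesis such as the present one.

**Alternative 3:** C12–C14 and C15–C18 are cut. Diene A6, built on ring C, would add methyl (E)-crotonate A7 to give cyclohexene A8, and ozonolysis of the enol ether would later unzip the carbocycle to the lactone and methyl ketone needed for the cage.
- *Merits:* C12 and C14 are set together in a concerted step, with relative configuration fixed by the dienophile geometry. This is better controlled than the Michael addition of the chosen plan, where C14 depends on an acyclic transition state.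
- *Weak points:* the diene terminus that becomes quaternary C12 is fully substituted, and crotonates are sluggish dienophiles. A6 requires acylation and silylation of the ring C lactone in the presence of ring B, which is the same regiochemical problem. A8 has the wrong configuration next to the ester and needs later epimerisation.
- *Comparison:* the chosen plan offers a regiospecific enolate from a simple methylene lactone, a one-step acceptor and the same final acid closure. It concedes the stereochemical point and answers it with a catalyst-controlled fallback.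

Key step: step 18

Remark (assumption): L-proline is taken to induce the same absolute sense in triketone 3 as in the parent methyl series, so the angular allyl group of 5 is β; the descriptor is R only because allyl outranks the ring methylene.

Convention: atoms are numbered as in "The problem"; α/β refer to the decalin drawn with C1–C4 on the left and the C10 substituent up (β).

## Steps

Step 1
Reactants: 1 2-allylcyclohexane-1,3-dione; 2 methyl vinyl ketone (but-3-en-2-one)
Product: 3 2-allyl-2-(3-oxobutyl)cyclohexane-1,3-dione
Conditions: Et3N (cat.), EtOAc, rt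
Reagents that add atoms: none
Why: Michael addition of the stabilised dione enolate to the enone (first half of a Robinson annulation); no stereocentre is formed.

Step 2
Reactants: 3 2-allyl-2-(3-oxobutyl)cyclohexane-1,3-dione
Product: 5 (R)-8a-allyl-3,4,8,8a-tetrahydronaphthalene-1,6(2H,7H)-dione (10β-allyl-Δ4-octalin-3,9-dione), via bicyclic ketol 4 (not isolated)
Conditions: L-proline (30 mol %), DMSO, rt
Reagents that add atoms: none
Why: Hajos–Parrish–Eder–Sauer–Wiechert reaction: the proline enamine of the side-chain ketone adds to one of the two enantiotopic ring carbonyls through a hydrogen-bonded transition state, which sets C10, and ketol 4 dehydrates in the flask.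

Step 3
Reactants: 5 (R)-8a-allyl-3,4,8,8a-tetrahydronaphthalene-1,6(2H,7H)-dione
Product: 6 10β-allyl-9β-hydroxy-Δ4-octalin-3-one
Conditions: NaBH4 (0.3 equiv), EtOH, −10 °C
Reagents that add atoms: none
Why: Chemoselective borohydride reduction of the saturated ketone beside the less electrophilic enone; axial hydride attack opposite the angular allyl group gives the equatorial 9β-alcohol.

Step 4
Reactants: 6 10β-allyl-9β-hydroxy-Δ4-octalin-3-one
Product: 7 10β-allyl-9β-benzyloxy-Δ4-octalin-3-one
Conditions: benzyl 2,2,2-trichloroacetimidate, TfOH (cat.), CH2Cl2/cyclohexane, rt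
Reagents that add atoms: benzyl 2,2,2-trichloroacetimidate, N=C(OCc1ccccc1)C(Cl)(Cl)Cl
Why: Acid-catalysed O-benzylation with the imidate avoids basic conditions on the enolisable enone; the benzyl ether survives the base and oxidation steps and falls off in the hydrogenation of step 12.

Step 5
Reactants: 7 10β-allyl-9β-benzyloxy-Δ4-octalin-3-one
Product: 9 10β-allyl-9β-benzyloxy-4,4-dimethyl-Δ5-octalin-3-one, via monomethyl enone 8 (not isolated)
Conditions: KOt-Bu (3 equiv), MeI (excess), t-BuOH/THF, rt
Reagents that add atoms: iodomethane, CI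
Why: Deconjugative double α-alkylation of the enone through its extended dienolates, standard for Wieland–Miescher-type enones; the second methylation moves the alkene to C5=C6.

Step 6
Reactants: 9 10β-allyl-9β-benzyloxy-4,4-dimethyl-Δ5-octalin-3-one
Product: 10 10β-allyl-9β-benzyloxy-3,3-ethylenedioxy-4,4-dimethyl-Δ5-octalin
Conditions: ethylene glycol, TsOH·H2O (cat.), benzene, reflux (Dean–Stark)
Reagents that add atoms: ethylene glycol, OCCO
Why: Acid-catalysed ketalization; it masks C3 against the enolate and hydride steps that follow, and the alkene cannot move because C4 and C10 are quaternary.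

Step 7
Reactants: 10 10β-allyl-9β-benzyloxy-3,3-ethylenedioxy-4,4-dimethyl-Δ5-octalin
Product: 11 10β-allyl-9β-benzyloxy-3,3-ethylenedioxy-4,4-dimethyl-Δ5-octalin-7-one
Conditions: CrO3 (excess), 3,5-dimethylpyrazole, CH2Cl2, −20 °C
Reagents that add atoms: chromium trioxide, O=[Cr](=O)=O
Why: Allylic oxidation with hexavalent chromium at C7, the only allylic CH2 of the trisubstituted ring alkene; the monosubstituted allyl alkene is much less reactive toward this reagent.

Step 8
Reactants: 11 10β-allyl-9β-benzyloxy-3,3-ethylenedioxy-4,4-dimethyl-Δ5-octalin-7-one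
Product: 12 9β-benzyloxy-3,3-ethylenedioxy-4,4-dimethyl-10β-[(E)-prop-1-enyl]-Δ5-octalin-7-one
Conditions: RuHCl(CO)(PPh3)3 (5 mol %), toluene, 80 °C
Reagents that add atoms: none
Why: Metal-hydride-catalysed alkene isomerisation (hydrometalation, β-hydride elimination) moves the terminal alkene one position inward; the ring enone has no hydrogen on C4 or C10 and cannot migrate.

Step 9
Reactants: 12 9β-benzyloxy-3,3-ethylenedioxy-4,4-dimethyl-10β-[(E)-prop-1-enyl]-Δ5-octalin-7-one
Product: 14 9β-benzyloxy-3,3-ethylenedioxy-10β-hydroxymethyl-4,4-dimethyl-Δ5-octalin-7-one, via aldehyde 13 (not isolated)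
Conditions: O3 (1 equiv), pyridine, CH2Cl2, −78 °C; then MeOH, NaBH4, −78 °C
Reagents that add atoms: ozone, [O-][O+]=O
Why: Ozonolysis: the electron-rich 1,2-disubstituted alkene reacts ahead of the hindered, conjugated ring alkene, and borohydride at −78 °C reduces the neopentyl aldehyde but not the enone.

Step 10
Reactants: 14 9β-benzyloxy-3,3-ethylenedioxy-10β-hydroxymethyl-4,4-dimethyl-Δ5-octalin-7-one
Product: 15 9β-benzyloxy-3,3-ethylenedioxy-4,4-dimethyl-10β-(triethylsilyloxymethyl)-Δ5-octalin-7-one
Conditions: Et3SiCl, imidazole, CH2Cl2, 0 °C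
Reagents that add atoms: chlorotriethylsilane, CC[Si](Cl)(CC)CC
Why: Silyl ether formation; the silyl group prevents oxa-Michael addition of the C19 oxygen in step 11 and keeps the angular group from anchoring the hydrogenation catalyst on the β face in step 12.

Step 11
Reactants: 15 9β-benzyloxy-3,3-ethylenedioxy-4,4-dimethyl-10β-(triethylsilyloxymethyl)-Δ5-octalin-7-one
Product: 19 9β-benzyloxy-3,3-ethylenedioxy-4,4-dimethyl-8-methylene-10β-(triethylsilyloxymethyl)-Δ5-octalin-7-one, via lithium enolate 16 (not isolated), via Mannich base 17 (not isolated), via methiodide 18 (not isolated)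
Conditions: LiN(SiMe3)2, THF, −78 °C; Me2N=CH2 I, −78 → 0 °C; then MeI, CH2Cl2, rt; then DBU, rt
Reagents that add atoms: N,N-dimethylmethyleneiminium iodide (Eschenmoser's salt), C=[N+](C)C.[I-]; iodomethane, CI (its methyl stays only in intermediate 18)
Why: Mannich reaction of the only possible enolate (C8; C6 is vinylic and C4 quaternary) followed by quaternisation and β-elimination gives the α-methylene ketone; the low temperature keeps the β-benzyloxy enolate from eliminating.

Step 12
Reactants: 19 9β-benzyloxy-3,3-ethylenedioxy-4,4-dimethyl-8-methylene-10β-(triethylsilyloxymethyl)-Δ5-octalin-7-one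
Product: 21 3,3-ethylenedioxy-9β-hydroxy-4,4,8β-trimethyl-10β-(triethylsilyloxymethyl)-5α-decalin-7-one, via methyl enone 20 (not isolated)
Conditions: H2 (1 atm), RhCl(PPh3)3 (cat.), benzene, rt; filtration; then H2 (3 atm), Pd/C, EtOAc, rt
Reagents that add atoms: none
Why: Catalytic hydrogenation in two stages: the homogeneous rhodium catalyst reduces the exocyclic alkene without allylic C–O hydrogenolysis or alkene migration, then palladium reduces the hindered enone alkene and cleaves the benzyl ether. Both C=C bonds take up hydrogen on the α face, opposite the axial C19 group and the 4β-methyl, which gives the axial 8β-methyl and the trans ring fusion.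

Step 13
Reactants: 21 3,3-ethylenedioxy-9β-hydroxy-4,4,8β-trimethyl-10β-(triethylsilyloxymethyl)-5α-decalin-7-one
Product: 22 3,3-ethylenedioxy-4,4,8β-trimethyl-10β-(triethylsilyloxymethyl)-5α-decalin-7β,9β-diol
Conditions: NaBH4, MeOH/THF, −20 → 0 °C
Reagents that add atoms: none
Why: Borohydride reduction with axial hydride attack on C7 from the α face, where only the axial hydrogens on C5 and C9 stand, while the equatorial approach is blocked by the axial 8β-methyl; the equatorial 7β-alcohol should result.

Step 14
Reactants: 22 3,3-ethylenedioxy-4,4,8β-trimethyl-10β-(triethylsilyloxymethyl)-5α-decalin-7β,9β-diol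
Product: 23 7β-(tert-butyldimethylsilyloxy)-3,3-ethylenedioxy-4,4,8β-trimethyl-10β-(triethylsilyloxymethyl)-5α-decalin-9β-ol
Conditions: t-BuMe2SiOTf (1.1 equiv), 2,6-lutidine, CH2Cl2, −78 °C
Reagents that add atoms: tert-butyldimethylsilyl trifluoromethanesulfonate, CC(C)(C)[Si](C)(C)OS(=O)(=O)C(F)(F)F
Why: Sterically controlled silylation: the C7 hydroxyl has a CH2 neighbour, whereas the C9 hydroxyl lies between the quaternary C10 and the methyl-bearing C8 and should stay free.

Step 15
Reactants: 23 7β-(tert-butyldimethylsilyloxy)-3,3-ethylenedioxy-4,4,8β-trimethyl-10β-(triethylsilyloxymethyl)-5α-decalin-9β-ol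
Product: 24 7β-(tert-butyldimethylsilyloxy)-3,3-ethylenedioxy-4,4,8β-trimethyl-10β-(triethylsilyloxymethyl)-5α-decalin-9-one
Conditions: Dess–Martin periodinane, NaHCO3, CH2Cl2, rt
Reagents that add atoms: none
Why: Hypervalent iodine oxidation of a hindered secondary alcohol under buffered, near-neutral conditions, which should leave the axial C8 methyl unepimerised and the β-silyloxy group in place.

Step 16
Reactants: 24 7β-(tert-butyldimethylsilyloxy)-3,3-ethylenedioxy-4,4,8β-trimethyl-10β-(triethylsilyloxymethyl)-5α-decalin-9-one; 25 ethyl 2-(bromomethyl)acrylate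
Product: 27 dioxolane-protected α-methylene spirolactone (7β-OTBS/19-OTES; lactone oxygen β and C11 α on C9), via zinc alkoxide 26 (not isolated)
Conditions: Zn (activated), THF, 45 °C; aq. NH4Cl
Reagents that add atoms: zinc, [Zn] (retained only in intermediate 26)
Why: Dreiding–Schmidt reaction (Barbier-type addition of the 2-alkoxycarbonylallyl zinc reagent, then lactonization of the alkoxide onto the ester); the reagent adds axially from the α face, anti to both β-axial neighbours (C19 and the C8 methyl), so the new C–C bond is α and the oxygen β.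

Step 17
Reactants: 27 dioxolane-protected α-methylene spirolactone (7β-OTBS/19-OTES)
Product: 28 7β-(tert-butyldimethylsilyloxy)-10β-hydroxymethyl-4,4,8β-trimethyl-3-oxo-5α-decalin-9-spiro-α-methylene-γ-butyrolactone
Conditions: pyridinium p-toluenesulfonate (cat.), acetone/H2O (10:1), 45 °C
Reagents that add atoms: water, O
Why: Mild acid hydrolysis: the dioxolane of the hindered ketone and the primary triethylsilyl ether are cleaved under conditions that a secondary tert-butyldimethylsilyl ether withstands.

Step 18
Reactants: 28 7β-(tert-butyldimethylsilyloxy)-10β-hydroxymethyl-4,4,8β-trimethyl-3-oxo-5α-decalin-9-spiro-α-methylene-γ-butyrolactone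
Product: 30 isopropyl bis-spirolactone (ring A with 5-isopropyl; 7β-OTBS; 8β-methyl; δ-lactone B on C10; α-methylene-γ-lactone on C9), via ketene 29 (not isolated)
Conditions: hν (300 nm, Pyrex), degassed benzene (5 mM), rt
Reagents that add atoms: none
Why: Norrish type 1 photolactonization. n→π* excitation of the C3 ketone is followed by α-cleavage of C3–C4, the only cleavage that releases a tertiary radical, and the acyl/alkyl biradical disproportionates by transfer of a C2 hydrogen to C4, which gives ketene 29 and the isopropyl group. The closest known reaction type is the photolysis of 4,4-dimethyl-3-keto terpenoids and 2,2-dimethylcyclohexanones to seco acids or esters through ketenes, including the variant in which a hydroxyl of the same molecule captures the ketene. Ring B closes by addition of the C19 hydroxyl to the ketene carbon C3, a six-membered closure that is exo with respect to the C=O bond, followed by enol-to-ester tautomerisation; C3–O19 is the only new skeletal bond. No stereocentre is created: C4 becomes an isopropyl carbon, and C5 and C10 take no part in the cleavage, so the trans ring fusion becomes the cis relation of C19–O and the isopropyl group on ring A. The selectivity needed is cleavage on the C4 side, secured by the gem-dimethyl group; hydrogen transfer toward the ketene and not to the acyl carbon, which the substrate does not control and is the main uncertainty; and capture by the right oxygen, secured because C19–OH is the only free hydroxyl and is held axial over C2–C3. The α-methylene lactone does not absorb at 300 nm, and α-cleavage of the excited ketone should be faster than energy transfer or radical addition to it.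

Step 19
Reactants: 31 methyl 4,4-dimethoxy-3-oxopentanoate; 32 acetaldehyde
Product: 33 methyl 2-ethylidene-4,4-dimethoxy-3-oxopentanoate (E/Z mixture, drawn E)
Conditions: piperidine (cat.), AcOH (cat.), CH2Cl2, 4 Å molecular sieves, 0 °C
Reagents that add atoms: none
Why: Knoevenagel condensation of the β-keto ester with the aldehyde; the alkene geometry is of no consequence because C15 becomes epimerisable after the addition.

Step 20
Reactants: 30 isopropyl bis-spirolactone; 33 methyl 2-ethylidene-4,4-dimethoxy-3-oxopentanoate
Product: 35 Michael adduct (12R,14S; β-keto ester side chain on C12; C15 as epimer mixture), via lithium enolate 34 (not isolated)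
Conditions: LiBH(s-Bu)3 (1.05 equiv), THF, −78 °C; then 33, −78 → −40 °C; aq. NH4Cl
Reagents that add atoms: lithium tri-sec-butylborohydride, [Li+].CCC(C)[BH-](C(C)CC)C(C)CC (lithium retained only in intermediate 34)
Why: Conjugate reduction–Michael addition: hydride adds to the exocyclic enoate, which makes the C12 methyl and the C12 enolate regiospecifically and leaves the δ-lactone untouched, and the enolate adds to the alkylidene β-keto ester. The acceptor should approach the enolate face turned toward C8–H and away from the C1 methylene of ring B, which sets C12; C14 is expected from a lithium-bridged synclinal transition state in which C15 sits beside the small C12 methyl, the C14 methyl is anti to C13 and the C14 hydrogen faces C11.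

Step 21
Reactants: 35 Michael adduct
Product: 36 (15R,18S)-hydroxy ester (C18 secondary alcohol; C17 dimethyl ketal)
Conditions: NaBH4, MeOH/THF, −20 °C
Reagents that add atoms: none
Why: Borohydride reduction of the ketone of an α-substituted β-keto ester under non-chelating conditions; the polar Felkin–Anh model (ester anti to the incoming hydride) predicts the 15,18-anti isomer needed, C15 equilibrates through the enol before reduction, and the lactones are not reduced at this temperature.

Step 22
Reactants: 36 (15R,18S)-hydroxy ester
Product: 38 7-O-TBS isopropyl cage compound (4-deoxy-7-O-silyl chermebilaene B), via methyl ketol 37 (not isolated)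
Conditions: TsOH·H2O (cat.), acetone/H2O (20:1), rt; then toluene, 4 Å molecular sieves, 50 °C
Reagents that add atoms: water, O
Why: Acid-catalysed ketal hydrolysis, then a cascade of hemiketalisation, lactonization and orthoester formation: the ring C lactone oxygen adds to the C17 ketone, the C17 oxygen closes on the ester with loss of methanol, and the C18 hydroxyl captures the dialkoxycarbenium ion at C13. C13 and C17 are fixed by the tethers, and only the (15R,18S) isomer can close; the other isomers can equilibrate through the enediol of ketol 37.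

Step 23
Reactants: 38 7-O-TBS isopropyl cage compound
Product: 39 7-O-TBS chermebilaene B
Conditions: methyl(trifluoromethyl)dioxirane in 1,1,1-trifluoroacetone, CH2Cl2, −20 → 0 °C
Reagents that add atoms: methyl(trifluoromethyl)dioxirane, CC1(OO1)C(F)(F)F
Why: Dioxirane C–H hydroxylation (concerted oxygen insertion); C4–H is the only tertiary C–H without an oxygen-bearing carbon within two bonds, and the C7 carbinol C–H is axial and shielded by the silyl group and C11.

Step 24
Reactants: 39 7-O-TBS chermebilaene B
Product: 40 chermebilaene B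
Conditions: HF·pyridine, pyridine, THF, 0 °C → rt
Reagents that add atoms: none
Why: Fluoride-mediated cleavage of the silyl ether under buffered conditions that the lactones, the orthoester–ketal cage and the tertiary alcohol should tolerate.

## Compound list

1 | 2-allylcyclohexane-1,3-dione | C=CCC1C(=O)CCCC1=O | starting material
2 | methyl vinyl ketone | CC(=O)C=C | starting material
3 | 2-allyl-2-(3-oxobutyl)cyclohexane-1,3-dione | CC(=O)CCC1(CC=C)C(=O)CCCC1=O | intermediate
4 | cis-fused bicyclic ketol (10β-allyl-5β-hydroxydecalin-3,9-dione) | C=CC[C@]12CCC(=O)C[C@@]1(O)CCCC2=O | intermediate (not isolated)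
5 | (R)-8a-allyl-3,4,8,8a-tetrahydronaphthalene-1,6(2H,7H)-dione | C=CC[C@]12CCC(=O)C=C1CCCC2=O | intermediate
6 | 10β-allyl-9β-hydroxy-Δ4-octalin-3-one | C=CC[C@]12CCC(=O)C=C1CCC[C@@H]2O | intermediate
7 | 10β-allyl-9β-benzyloxy-Δ4-octalin-3-one | C=CC[C@]12CCC(=O)C=C1CCC[C@@H]2OCc3ccccc3 | intermediate
8 | 10β-allyl-9β-benzyloxy-4-methyl-Δ4-octalin-3-one | C=CC[C@]12CCC(=O)C(C)=C1CCC[C@@H]2OCc3ccccc3 | intermediate (not isolated)
9 | 10β-allyl-9β-benzyloxy-4,4-dimethyl-Δ5-octalin-3-one | C=CC[C@]12CCC(=O)C(C)(C)C1=CCC[C@@H]2OCc3ccccc3 | intermediate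
10 | 10β-allyl-9β-benzyloxy-3,3-ethylenedioxy-4,4-dimethyl-Δ5-octalin | C=CC[C@]12CCC3(OCCO3)C(C)(C)C1=CCC[C@@H]2OCc4ccccc4 | intermediate
11 | 10β-allyl-9β-benzyloxy-3,3-ethylenedioxy-4,4-dimethyl-Δ5-octalin-7-one | C=CC[C@]12CCC3(OCCO3)C(C)(C)C1=CC(=O)C[C@@H]2OCc4ccccc4 | intermediate
12 | 9β-benzyloxy-3,3-ethylenedioxy-4,4-dimethyl-10β-[(E)-prop-1-enyl]-Δ5-octalin-7-one | C/C=C/[C@]12CCC3(OCCO3)C(C)(C)C1=CC(=O)C[C@@H]2OCc4ccccc4 | intermediate
13 | 10β-formyl analogue of 12 | O=C[C@]12CCC3(OCCO3)C(C)(C)C1=CC(=O)C[C@@H]2OCc4ccccc4 | intermediate (not isolated)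
14 | 9β-benzyloxy-3,3-ethylenedioxy-10β-hydroxymethyl-4,4-dimethyl-Δ5-octalin-7-one | OC[C@]12CCC3(OCCO3)C(C)(C)C1=CC(=O)C[C@@H]2OCc4ccccc4 | intermediate
15 | 19-O-triethylsilyl ether of 14 | CC[Si](CC)(CC)OC[C@]12CCC3(OCCO3)C(C)(C)C1=CC(=O)C[C@@H]2OCc4ccccc4 | intermediate
16 | lithium C7–C8 enolate of 15 | CC[Si](CC)(CC)OC[C@]12CCC3(OCCO3)C(C)(C)C1=CC(O[Li])=C[C@@H]2OCc4ccccc4 | intermediate (not isolated)
17 | 8α-(dimethylaminomethyl) derivative of 15 (Mannich base) | CC[Si](CC)(CC)OC[C@]12CCC3(OCCO3)C(C)(C)C1=CC(=O)[C@@H](CN(C)C)[C@@H]2OCc4ccccc4 | intermediate (not isolated)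
18 | trimethylammoniomethyl iodide derived from 17 | CC[Si](CC)(CC)OC[C@]12CCC3(OCCO3)C(C)(C)C1=CC(=O)[C@@H](C[N+](C)(C)C)[C@@H]2OCc4ccccc4.[I-] | intermediate (not isolated)
19 | 9β-benzyloxy-3,3-ethylenedioxy-4,4-dimethyl-8-methylene-10β-(triethylsilyloxymethyl)-Δ5-octalin-7-one | CC[Si](CC)(CC)OC[C@]12CCC3(OCCO3)C(C)(C)C1=CC(=O)C(=C)[C@@H]2OCc4ccccc4 | intermediate
20 | 9β-benzyloxy-3,3-ethylenedioxy-4,4,8β-trimethyl-10β-(triethylsilyloxymethyl)-Δ5-octalin-7-one | C[C@H]1C(=O)C=C2C(C)(C)C3(OCCO3)CC[C@]2(CO[Si](CC)(CC)CC)[C@H]1OCc4ccccc4 | intermediate (not isolated)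
21 | 3,3-ethylenedioxy-9β-hydroxy-4,4,8β-trimethyl-10β-(triethylsilyloxymethyl)-5α-decalin-7-one | C[C@H]1C(=O)C[C@H]2C(C)(C)C3(OCCO3)CC[C@]2(CO[Si](CC)(CC)CC)[C@H]1O | intermediate
22 | 3,3-ethylenedioxy-4,4,8β-trimethyl-10β-(triethylsilyloxymethyl)-5α-decalin-7β,9β-diol | C[C@H]1[C@@H](O)C[C@H]2C(C)(C)C3(OCCO3)CC[C@]2(CO[Si](CC)(CC)CC)[C@H]1O | intermediate
23 | 7β-(tert-butyldimethylsilyloxy)-3,3-ethylenedioxy-4,4,8β-trimethyl-10β-(triethylsilyloxymethyl)-5α-decalin-9β-ol | C[C@H]1[C@@H](O[Si](C)(C)C(C)(C)C)C[C@H]2C(C)(C)C3(OCCO3)CC[C@]2(CO[Si](CC)(CC)CC)[C@H]1O | intermediate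
24 | 7β-(tert-butyldimethylsilyloxy)-3,3-ethylenedioxy-4,4,8β-trimethyl-10β-(triethylsilyloxymethyl)-5α-decalin-9-one | C[C@H]1[C@@H](O[Si](C)(C)C(C)(C)C)C[C@H]2C(C)(C)C3(OCCO3)CC[C@]2(CO[Si](CC)(CC)CC)C1=O | intermediate
25 | ethyl 2-(bromomethyl)acrylate | C=C(CBr)C(=O)OCC | starting material
26 | bromozinc 9β-alkoxide of the 9α-[2-(ethoxycarbonyl)allyl] adduct of 24 | C[C@H]1[C@@H](O[Si](C)(C)C(C)(C)C)C[C@H]2C(C)(C)C3(OCCO3)CC[C@]2(CO[Si](CC)(CC)CC)[C@]1(O[Zn]Br)CC(=C)C(=O)OCC | intermediate (not isolated)
27 | 9-spiro α-methylene-γ-butyrolactone (O9 β, C11 α) with 3,3-ethylenedioxy, 4,4,8β-trimethyl, 7β-OTBS and 10β-CH2OTES on the 5α-decalin | C[C@H]1[C@@H](O[Si](C)(C)C(C)(C)C)C[C@H]2C(C)(C)C3(OCCO3)CC[C@]2(CO[Si](CC)(CC)CC)[C@]12CC(=C)C(=O)O2 | intermediate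
28 | 7β-(tert-butyldimethylsilyloxy)-10β-hydroxymethyl-4,4,8β-trimethyl-3-oxo-5α-decalin-9-spiro-α-methylene-γ-butyrolactone (precursor of the key step) | C[C@H]1[C@@H](O[Si](C)(C)C(C)(C)C)C[C@H]2C(C)(C)C(=O)CC[C@]2(CO)[C@]12CC(=C)C(=O)O2 | intermediate
29 | ketene (C2=C3=O) with isopropyl on C5 and free C19 hydroxyl | C[C@H]1[C@@H](O[Si](C)(C)C(C)(C)C)C[C@@H](C(C)C)[C@](CO)(CC=C=O)[C@]12CC(=C)C(=O)O2 | intermediate (not isolated)
30 | isopropyl bis-spirolactone: ring A with 5-isopropyl, 7β-OTBS, 8β-methyl, δ-lactone B spiro at C10, α-methylene-γ-lactone spiro at C9 | C[C@H]1[C@@H](O[Si](C)(C)C(C)(C)C)C[C@@H](C(C)C)[C@]2(CCC(=O)OC2)[C@]12CC(=C)C(=O)O2 | intermediate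
31 | methyl 4,4-dimethoxy-3-oxopentanoate | COC(=O)CC(=O)C(C)(OC)OC | starting material
32 | acetaldehyde | CC=O | starting material
33 | methyl (E)-2-ethylidene-4,4-dimethoxy-3-oxopentanoate (used as E/Z mixture) | C/C=C(/C(=O)OC)C(=O)C(C)(OC)OC | intermediate
34 | lithium enolate of the α-methyl γ-lactone (C12=C13–OLi) | C[C@H]1[C@@H](O[Si](C)(C)C(C)(C)C)C[C@@H](C(C)C)[C@]2(CCC(=O)OC2)[C@]12CC(C)=C(O[Li])O2 | intermediate (not isolated)
35 | (12R,14S) Michael adduct: γ-lactone with 12-methyl and 12-[CH(CH3)CH(CO2CH3)C(=O)C(OCH3)2CH3]; C15 epimer mixture | C[C@H]1[C@@H](O[Si](C)(C)C(C)(C)C)C[C@@H](C(C)C)[C@]2(CCC(=O)OC2)[C@]12C[C@@](C)(C(=O)O2)[C@@H](C)C(C(=O)OC)C(=O)C(C)(OC)OC | intermediate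
36 | (12R,14S,15R,18S) hydroxy ester with C17 dimethyl ketal | C[C@H]1[C@@H](O[Si](C)(C)C(C)(C)C)C[C@@H](C(C)C)[C@]2(CCC(=O)OC2)[C@]12C[C@@](C)(C(=O)O2)[C@@H](C)[C@@H](C(=O)OC)[C@H](O)C(C)(OC)OC | intermediate
37 | (15R,18S) methyl ketol (C18–OH, C17=O) | C[C@H]1[C@@H](O[Si](C)(C)C(C)(C)C)C[C@@H](C(C)C)[C@]2(CCC(=O)OC2)[C@]12C[C@@](C)(C(=O)O2)[C@@H](C)[C@@H](C(=O)OC)[C@H](O)C(C)=O | intermediate (not isolated)
38 | 7-O-TBS isopropyl cage compound (4-deoxy-7-O-silyl chermebilaene B) | C[C@H]1[C@@H](O[Si](C)(C)C(C)(C)C)C[C@@H](C(C)C)[C@]2(CCC(=O)OC2)[C@]12C[C@]1(C)[C@@H](C)[C@H]3C(=O)O[C@@]4(C)O[C@@]1(O[C@@H]34)O2 | intermediate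
39 | 7-O-TBS chermebilaene B | C[C@H]1[C@@H](O[Si](C)(C)C(C)(C)C)C[C@@H](C(C)(C)O)[C@]2(CCC(=O)OC2)[C@]12C[C@]1(C)[C@@H](C)[C@H]3C(=O)O[C@@]4(C)O[C@@]1(O[C@@H]34)O2 | intermediate
40 | chermebilaene B (5R,7S,8S,9S,10S,12R,13S,14S,15R,17S,18S in the numbering used here) | C[C@H]1[C@@H](O)C[C@@H](C(C)(C)O)[C@]2(CCC(=O)OC2)[C@]12C[C@]1(C)[C@@H](C)[C@H]3C(=O)O[C@@]4(C)O[C@@]1(O[C@@H]34)O2 | target

## Step count and least certain steps

Total: 24 steps (23 in the main line plus the one-step preparation of acceptor 33). Longest linear sequence: 23 steps (steps 1–18 and 20–24).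

**Step 18 (key step).** The biradical may partition toward hydrogen transfer from C5 or a C4 methyl to the acyl carbon, giving unsaturated aldehydes, and the ketene may be lost by oligomerisation before the neopentyl hydroxyl adds; neither branch is controlled by the substrate. The fallback avoids photochemistry. It sets out from 28: Baeyer–Villiger oxidation (m-chloroperbenzoic acid, NaHCO3, CH2Cl2) with migration of the tertiary C4 gives the seven-membered lactone F1, and acid-catalysed acyl transfer to the C19 hydroxyl gives the tertiary alcohol bis-lactone F2. F2 is taken through the operations of steps 20–22 (one extra equivalent of LiBH(s-Bu)3 for the free hydroxyl) by way of Michael adduct F3 and hydroxy ester F4, and returns to the route at 39, so that step 23 is not needed.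

**Step 20.** Facial selection on the acceptor (C14) rests on an acyclic transition state and may be poor, and proton transfer from the γ-methyl of 33 to the basic enolate may compete with C–C bond formation. The fallback replaces the lithium enolate by a Lewis-acid pathway. It sets out from 30: 1,4-hydrosilylation (Et3SiH, RhCl(PPh3)3) gives the triethylsilyl ketene acetal F5, and a Mukaiyama–Michael addition to 33 catalysed by Cu(OTf)2 (divalent copper) with a chiral bis(oxazoline) ligand, whose enantiomer selects the acceptor face, returns to the route at 35 after hydrolytic work-up.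

**Step 22.** Closure may stop at the hemiketal lactone, the β-hydroxy ester may dehydrate under acid, the silyl ether may be lost, and the equilibration of wrong C15/C18 isomers through the enediol may be too slow. The fallback closes the cage in stages. It sets out from 36: mild hydrolysis (aqueous AcOH) and lactolisation (Et3N) give the hydroxy lactol lactone F6, and silylation (Me3SiCl, imidazole) gives the bis(trimethylsilyl) ether F7. Catalytic Me3SiOTf at −40 °C then converts the ring C lactone carbonyl and the two silyl ethers into the orthoester with loss of the disiloxane, which returns to the route at 38.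

**Step 23.** Oxidation may occur at the C7 carbinol C–H next to the silyl ether or at the ring tertiary C–H bonds (C5, C14), and over-oxidation is possible. The fallback changes the protecting group to one that deactivates C7–H electronically. It sets out from 38: HF·pyridine gives the 7-hydroxy isopropyl cage compound F8, and trifluoroacetic anhydride with pyridine gives the 7-trifluoroacetate F9. The same dioxirane gives the 7-trifluoroacetate tertiary alcohol F10, and NaHCO3 in MeOH removes the ester and returns to the route at 40. The Baeyer–Villiger detour described for step 18 also bypasses this step.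

**Step 12.** The hindered conjugated C5=C6 bond may resist hydrogenation or take up hydrogen without facial control, and palladium may cause allylic C–O hydrogenolysis or alkene migration toward C9 if the first stage is incomplete. The fallback uses non-catalytic reductions. It sets out from 19: diimide (potassium azodicarboxylate, AcOH) reduces only the exocyclic alkene under steric control to give 20, and Li in NH3/THF with t-BuOH (one equivalent) reduces the enone to the trans-decalone by axial protonation at C5 and cleaves the benzyl ether, returning to the route at 21; no new compound is involved.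

## Further compounds

F1 | step 18 | seven-membered lactone (O inserted between C3 and C4) of 28 | C[C@H]1[C@@H](O[Si](C)(C)C(C)(C)C)C[C@H]2C(C)(C)OC(=O)CC[C@]2(CO)[C@]12CC(=C)C(=O)O2
F2 | step 18 | tertiary alcohol bis-lactone (4-hydroxy analogue of 30) | C[C@H]1[C@@H](O[Si](C)(C)C(C)(C)C)C[C@@H](C(C)(C)O)[C@]2(CCC(=O)OC2)[C@]12CC(=C)C(=O)O2
F3 | step 18 | 4-hydroxy analogue of Michael adduct 35 | C[C@H]1[C@@H](O[Si](C)(C)C(C)(C)C)C[C@@H](C(C)(C)O)[C@]2(CCC(=O)OC2)[C@]12C[C@@](C)(C(=O)O2)[C@@H](C)C(C(=O)OC)C(=O)C(C)(OC)OC
F4 | step 18 | 4-hydroxy analogue of hydroxy ester 36 | C[C@H]1[C@@H](O[Si](C)(C)C(C)(C)C)C[C@@H](C(C)(C)O)[C@]2(CCC(=O)OC2)[C@]12C[C@@](C)(C(=O)O2)[C@@H](C)[C@@H](C(=O)OC)[C@H](O)C(C)(OC)OC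
F5 | step 20 | triethylsilyl ketene acetal of the α-methyl γ-lactone | C[C@H]1[C@@H](O[Si](C)(C)C(C)(C)C)C[C@@H](C(C)C)[C@]2(CCC(=O)OC2)[C@]12CC(C)=C(O[Si](CC)(CC)CC)O2
F6 | step 22 | hydroxy lactol lactone (γ-lactone C15–C16–O–C17–C18 closed; C17–OH and C18–OH free) | C[C@H]1[C@@H](O[Si](C)(C)C(C)(C)C)C[C@@H](C(C)C)[C@]2(CCC(=O)OC2)[C@]12C[C@@](C)(C(=O)O2)[C@@H](C)[C@H]3C(=O)O[C@@](C)(O)[C@H]3O
F7 | step 22 | bis(trimethylsilyl) ether of F6 | C[C@H]1[C@@H](O[Si](C)(C)C(C)(C)C)C[C@@H](C(C)C)[C@]2(CCC(=O)OC2)[C@]12C[C@@](C)(C(=O)O2)[C@@H](C)[C@H]3C(=O)O[C@@](C)(O[Si](C)(C)C)[C@H]3O[Si](C)(C)C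
F8 | step 23 | 7-hydroxy isopropyl cage compound | C[C@H]1[C@@H](O)C[C@@H](C(C)C)[C@]2(CCC(=O)OC2)[C@]12C[C@]1(C)[C@@H](C)[C@H]3C(=O)O[C@@]4(C)O[C@@]1(O[C@@H]34)O2
F9 | step 23 | 7-trifluoroacetate of F8 | C[C@H]1[C@@H](OC(=O)C(F)(F)F)C[C@@H](C(C)C)[C@]2(CCC(=O)OC2)[C@]12C[C@]1(C)[C@@H](C)[C@H]3C(=O)O[C@@]4(C)O[C@@]1(O[C@@H]34)O2
F10 | step 23 | 7-trifluoroacetate of chermebilaene B | C[C@H]1[C@@H](OC(=O)C(F)(F)F)C[C@@H](C(C)(C)O)[C@]2(CCC(=O)OC2)[C@]12C[C@]1(C)[C@@H](C)[C@H]3C(=O)O[C@@]4(C)O[C@@]1(O[C@@H]34)O2
F0 | step 12 | none | none
A1 | alternative 1 | aldehyde with δ-lactone B, C4 triethylsilyl ether and (E)-but-2-en-2-yl group on C10 | O=CC[C@@H](C(C)(C)O[Si](CC)(CC)CC)[C@]1(CCC(=O)OC1)/C(C)=C/C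
A2 | alternative 1 | ring A/B methylenecyclohexanol | C[C@H]1[C@@H](O)C[C@@H](C(C)(C)O[Si](CC)(CC)CC)[C@]2(CCC(=O)OC2)C1=C
A3 | alternative 2 | ring A/B exocyclic alkene diacetate | C[C@H]1[C@@H](OC(C)=O)C[C@@H](C(C)(C)OC(C)=O)[C@]2(CCC(=O)OC2)C1=C
A4 | alternative 2 | methyl 3,5-dimethylorsellinate | COC(=O)c1c(C)c(C)c(O)c(C)c1O
A5 | alternative 2 | dearomatized spiro dihydrofuran-fused cyclohexadienone | C[C@H]1[C@@H](OC(C)=O)C[C@@H](C(C)(C)OC(C)=O)[C@]2(CCC(=O)OC2)[C@]12C[C@]3(C)C(C)=C(C(=O)OC)C(=O)C(C)=C3O2
A6 | alternative 3 | 1-silyloxy-3-alkoxy diene on the ring C dihydrofuran | C[C@H]1[C@@H](O[Si](C)(C)C(C)(C)C)C[C@@H](C(C)(C)O[Si](CC)(CC)CC)[C@]2(CCC(=O)OC2)[C@]12CC(C)=C(O2)/C(C)=C/O[Si](C)(C)C(C)(C)C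
A7 | alternative 3 | methyl (E)-crotonate | C/C=C/C(=O)OC
A8 | alternative 3 | cyclohexene-fused bicyclic enol ether | C[C@H]1[C@@H](O[Si](C)(C)C(C)(C)C)C[C@@H](C(C)(C)O[Si](CC)(CC)CC)[C@]2(CCC(=O)OC2)[C@]12C[C@]3(C)[C@@H](C)[C@H](C(=O)OC)[C@H](O[Si](C)(C)C(C)(C)C)C(C)=C3O2
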